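## Retrosynthetic overview

1. Target ⇒ penta-silyl ether cleaved by fluoride; its tertiary alcohol (oxolane C3–OH next to C2H2; numbering O1, C2H2, C3(OH)(benzyl), C4(CH2OH), C5(aryl)) ⇒ hydroboration–oxidation of the C2=C3 enol ether of a 2,3-dihydrofuran.
2. Dihydrofuran ⇒ Cloke–Wilson ring expansion of a cyclopropanecarbaldehyde: the three-membered carbocycle (future C3, C4, C5) takes up its own formyl C=O (future C2 and O1) and becomes the five-membered oxacycle.
3. Enabling feature: future C5 carries the electron-rich 4-alkoxy-3-methoxyphenyl ring A (donor) and future C3 is the formyl-bearing quaternary carbon (acceptor), so the cyclopropane C3–C5 bond is a donor–acceptor bond that ionises and recloses through oxygen (O1–C5).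
4. Cyclopropane ⇒ intramolecular cyclopropanation of an (E)-2-benzyl-3-arylallyl diazoacetate with a chiral dirhodium carboxamidate (sets future C4, the one ring stereocentre carried through); alkene ⇒ aldol condensation of a ring-A aldehyde that already bears the (1R,2R) side chain (Evans syn-aldol) with a 3-arylpropanal.
5. Ring order: cyclopropane and fused γ-lactone together (step 14) → lactone opened (step 15) → cyclopropane enlarged to the dihydrofuran (step 17) → oxolane (step 18).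

Key step: step 17

Abbreviations: TBS = tert-butyldimethylsilyl; TIPS = triisopropylsilyl; ArB = 3-methoxy-4-[(triisopropylsilyl)oxy]phenyl (ring B on the benzyl carbon, ring C in the side chain); ArA = 3-methoxy-4-{[(1R,2R)-1,3-bis[(tert-butyldimethylsilyl)oxy]-1-(ArB)propan-2-yl]oxy}phenyl (ring A with the protected side chain).

Assumption: one enantiomer of Rh2(MPPIM)4 is taken to attack the alkene face of 19 that gives the (1R,5S) ring fusion; that enantiomer is chosen by trial.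

## Route

Step 1
Reactants: 1 4-bromo-2-methoxyphenol
Product: 2 2-(4-bromo-2-methoxyphenoxy)acetic acid
Conditions: ClCH2CO2H, NaOH, H2O, reflux; then HCl
Reagents that add atoms: chloroacetic acid, OC(=O)CCl
Why: Williamson ether synthesis; the phenoxide displaces chloride from chloroacetate.

Step 2
Reactants: 2 2-(4-bromo-2-methoxyphenoxy)acetic acid; 3 (S)-4-benzyloxazolidin-2-one
Product: 4 (S)-4-benzyl-3-[2-(4-bromo-2-methoxyphenoxy)acetyl]oxazolidin-2-one
Conditions: DCC, DMAP (cat.), CH2Cl2, 0 °C → rt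
Reagents that add atoms: none
Why: Carbodiimide-mediated N-acylation of the oxazolidinone (Steglich-type acylation), which should be clean because the acid has no α-stereocentre.

Step 3
Reactants: 5 vanillin (4-hydroxy-3-methoxybenzaldehyde)
Product: 6 3-methoxy-4-[(triisopropylsilyl)oxy]benzaldehyde
Conditions: TIPSCl, imidazole, DMF, rt
Reagents that add atoms: triisopropylsilyl chloride, CC(C)[Si](Cl)(C(C)C)C(C)C
Why: Silylation of the phenol; the TIPS aryl ether should survive the bases and hydrides used later and falls to fluoride at the end.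

Step 4
Reactants: 4 (S)-4-benzyl-3-[2-(4-bromo-2-methoxyphenoxy)acetyl]oxazolidin-2-one; 6 3-methoxy-4-[(triisopropylsilyl)oxy]benzaldehyde
Product: 8 (S)-4-benzyl-3-[(2S,3R)-2-(4-bromo-2-methoxyphenoxy)-3-hydroxy-3-(ArB)propanoyl]oxazolidin-2-one, via dibutylboron Z-enolate 7 (not isolated)
Conditions: Bu2BOTf, iPr2NEt, CH2Cl2, −78 → 0 °C; then 6, −78 → 0 °C; pH 7 buffer, MeOH, H2O2
Reagents that add atoms: none
Why: Evans syn-aldol reaction: the Z-boron enolate 7 should react through a closed chair transition state in which the benzyl group of the (S)-auxiliary shields one enolate face, setting the aryloxy carbon (2S) and the carbinol carbon (3R) syn, which is the threo relationship of the side chain.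

Step 5
Reactants: 8 aldol adduct
Product: 9 (1R,2R)-2-(4-bromo-2-methoxyphenoxy)-1-(ArB)propane-1,3-diol
Conditions: LiBH4, H2O (1 equiv), Et2O/THF, 0 °C
Reagents that add atoms: none
Why: Reductive cleavage of the N-acyloxazolidinone to the primary alcohol; the auxiliary is released and neither stereocentre is touched (the aryloxy carbon changes descriptor only).

Step 6
Reactants: 9 (1R,2R)-2-(4-bromo-2-methoxyphenoxy)-1-(ArB)propane-1,3-diol
Product: 10 4-bromo-2-methoxyphenyl ether of (1R,2R)-1,3-bis[(tert-butyldimethylsilyl)oxy]-1-(ArB)propan-2-ol (ArA–Br)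
Conditions: TBSOTf, 2,6-lutidine, CH2Cl2, 0 °C
Reagents that add atoms: tert-butyldimethylsilyl triflate, CC(C)(C)[Si](C)(C)OS(=O)(=O)C(F)(F)F
Why: Silylation of the primary and the benzylic secondary alcohol with the reactive silyl triflate.

Step 7
Reactants: 10 ArA–Br
Product: 12 3-methoxy-4-{[(1R,2R)-1,3-bis[(tert-butyldimethylsilyl)oxy]-1-(ArB)propan-2-yl]oxy}benzaldehyde (ArA–CHO), via aryllithium 11 (not isolated)
Conditions: n-BuLi, THF, −78 °C; then DMF, −78 → 0 °C; H2O
Reagents that add atoms: N,N-dimethylformamide, CN(C)C=O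
Why: Bromine–lithium exchange followed by formylation of the aryllithium with DMF (Bouveault aldehyde synthesis); silyl ethers and the aryl alkyl ether should be inert at −78 °C.

Step 8
Reactants: 13 methyl 3-(4-hydroxy-3-methoxyphenyl)propanoate
Product: 14 methyl 3-(ArB)propanoate
Conditions: TIPSCl, imidazole, DMF, rt
Reagents that add atoms: triisopropylsilyl chloride, CC(C)[Si](Cl)(C(C)C)C(C)C
Why: Silylation of the phenol of ring B.

Step 9
Reactants: 14 methyl 3-(ArB)propanoate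
Product: 15 3-(ArB)propanal
Conditions: DIBAL-H, toluene, −78 °C; MeOH, aq. Rochelle salt
Reagents that add atoms: none
Why: Partial reduction of the ester; the tetrahedral aluminium hemiacetal should persist at −78 °C and release the aldehyde on work-up.

Step 10
Reactants: 12 ArA–CHO; 15 3-(ArB)propanal
Product: 16 (E)-3-(ArA)-2-[(ArB)methyl]prop-2-enal
Conditions: pyrrolidine (0.3 equiv), PhCO2H (0.3 equiv), CH2Cl2, rt → 40 °C, slow addition of 15 (1.5 equiv)
Reagents that add atoms: none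
Why: Amine-catalysed crossed aldol condensation (the enamine of 15 adds to the non-enolisable aldehyde 12, then dehydration); the conjugated product should form as the thermodynamic (E)-enal with aryl trans to formyl.

Step 11
Reactants: 16 (E)-3-(ArA)-2-[(ArB)methyl]prop-2-enal
Product: 17 (E)-3-(ArA)-2-[(ArB)methyl]prop-2-en-1-ol
Conditions: NaBH4, CeCl3·7H2O, MeOH, 0 °C
Reagents that add atoms: none
Why: Luche reduction; selective 1,2-reduction of the enal with the alkene geometry retained.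

Step 12
Reactants: 17 (E)-3-(ArA)-2-[(ArB)methyl]prop-2-en-1-ol
Product: 18 (E)-3-(ArA)-2-[(ArB)methyl]prop-2-en-1-yl 2-bromoacetate
Conditions: BrCH2COBr, pyridine, CH2Cl2, 0 °C
Reagents that add atoms: bromoacetyl bromide, BrCC(Br)=O
Why: O-Acylation of the primary allylic alcohol by the acid bromide.

Step 13
Reactants: 18 bromoacetate
Product: 19 (E)-3-(ArA)-2-[(ArB)methyl]prop-2-en-1-yl 2-diazoacetate
Conditions: TsNHNHTs, DBU, THF, 0 °C
Reagents that add atoms: N,N'-ditosylhydrazine, Cc1ccc(cc1)S(=O)(=O)NNS(=O)(=O)c1ccc(C)cc1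
Why: N-Alkylation of the ditosylhydrazide anion by the bromoacetate followed by base-induced loss of two sulfinates (a Bamford–Stevens-type elimination) should give the diazoacetate under mild conditions.

Step 14
Reactants: 19 diazoacetate
Product: 20 (1R,5S,6S)-6-(ArA)-5-[(ArB)methyl]-3-oxabicyclo[3.1.0]hexan-2-one
Conditions: Rh2(MPPIM)4 (dirhodium tetrakis[methyl 2-oxo-1-(3-phenylpropanoyl)imidazolidine-4-carboxylate], 1 mol %; ligand enantiomer chosen for (1R,5S,6S)-20), CH2Cl2, reflux, slow addition of 19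
Reagents that add atoms: none
Why: Intramolecular carbenoid cyclopropanation of an allylic diazoacetate: syn-stereospecific addition keeps the (E)-geometry (ring A exo and cis to the benzyl group), the tether enforces the cis ring fusion, and the chiral carboxamidate ligands choose the alkene face and so the absolute configuration of C1, C5 and C6.

Step 15
Reactants: 20 cyclopropane-fused lactone
Product: 21 [(1S,2R,3S)-3-(ArA)-1-[(ArB)methyl]cyclopropane-1,2-diyl]dimethanol
Conditions: LiBH4, THF, 0 °C → rt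
Reagents that add atoms: none
Why: Hydride reduction of the lactone to the diol; no cyclopropane bond is touched and the aryl silyl ethers should be spared.

Step 16
Reactants: 21 cyclopropane diol
Product: 22 [(1S,2R,3S)-3-(ArA)-1-[(ArB)methyl]-2-{[(tert-butyldimethylsilyl)oxy]methyl}cyclopropyl]methanol
Conditions: TBSCl (1.05 equiv), imidazole, CH2Cl2, −30 → 0 °C
Reagents that add atoms: tert-butyldimethylsilyl chloride, CC(C)(C)[Si](C)(C)Cl
Why: Selective silylation: the hydroxymethyl on the cyclopropane CH is less hindered than the neopentyl-type hydroxymethyl on the quaternary, benzyl-bearing carbon, which stays free.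

Step 17
Reactants: 22 mono-silylated cyclopropylmethanol
Product: 24 (2S,3R)-2-(ArA)-4-[(ArB)methyl]-3-{[(tert-butyldimethylsilyl)oxy]methyl}-2,3-dihydrofuran, via cyclopropanecarbaldehyde 23 (not isolated)
Conditions: DMP, NaHCO3, CH2Cl2, 0 °C; filter; then Sc(OTf)3 (5 mol %), 4 Å MS, CH2Cl2 (dilute), −20 → 0 °C; Et3N quench
Reagents that add atoms: none
Why: Dess–Martin oxidation gives aldehyde 23, a donor–acceptor cyclopropane whose C1–C3 bond lies between the formyl-bearing quaternary C1 and C3 carrying the 4-alkoxy-3-methoxyphenyl ring A; Sc(OTf)3 binds the formyl oxygen, the C1–C3 bond heterolyses to a benzylic cation/enolate zwitterion, and the enolate oxygen closes on the cation (Cloke–Wilson rearrangement, closest precedent the acid-catalysed ring expansion of 2-arylcyclopropanecarbaldehydes to 2-aryl-2,3-dihydrofurans). The one ring closed is the five-membered oxacycle, formed by O–C bond formation with the enolate C=C inside the new ring (5-enolendo collapse of the ion pair onto a trigonal cation), so the carbocycle is enlarged by the C=O unit with release of the cyclopropane strain. The only new stereocentre is the aryl-bearing C2 of the dihydrofuran: the benzylic C2–O bond can re-ionise under the Lewis acid, so C2 should be set under thermodynamic control trans to the untouched C3 stereocentre (CH2OTBS, from step 14), while the configurations of cyclopropane C1 and C3 are erased and do not matter. The step needs regioselective cleavage of C1–C3 rather than C1–C2 or C2–C3, which is secured because only C3 carries a cation-stabilising donor and only C1 the acceptor, and O- rather than C-closure, which is favoured because C-closure only re-forms the strained cyclopropane. Capture of the cation by ring B (six-membered Friedel–Crafts closure) and aldol-type reaction of the product with 23 are to be held back by dilution, low temperature, catalytic acid and an early amine quench.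

Step 18
Reactants: 24 dihydrofuran
Product: 26 (3S,4R,5S)-5-(ArA)-3-[(ArB)methyl]-4-{[(tert-butyldimethylsilyl)oxy]methyl}oxolan-3-ol, via tertiary alkylborane 25 (not isolated)
Conditions: BH3·THF, THF, 0 °C → rt; then NaBO3·4H2O, THF/H2O, rt
Reagents that add atoms: sodium perborate, [Na+].[Na+].O[B-]1(O)OO[B-](O)(O)OO1
Why: Hydroboration–oxidation of the enol ether: the ring oxygen should direct boron to the β-carbon (the benzyl-bearing carbon), syn addition should occur on the face anti to the adjacent CH2OTBS group, and oxidation with retention gives the tertiary alcohol cis to ring A with the benzyl group cis to CH2OTBS.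

Step 19
Reactants: 26 penta-silyl ether
Product: 27 (3S,4R,5S)-5-{4-[(1R,2R)-1,3-dihydroxy-1-(4-hydroxy-3-methoxyphenyl)propan-2-yl]oxy-3-methoxyphenyl}-3-[(4-hydroxy-3-methoxyphenyl)methyl]-4-(hydroxymethyl)oxolan-3-ol (target)
Conditions: TBAF, AcOH, THF, 0 °C → rt
Reagents that add atoms: none
Why: Fluoride-mediated cleavage of all five silyl ethers; acetic acid buffering keeps the liberated p-hydroxybenzylic alcohol and the acid-sensitive 2-aryloxolane away from strong base and strong acid.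

## Compound list

1 | 4-bromo-2-methoxyphenol | COc1cc(Br)ccc1O | starting material
2 | 2-(4-bromo-2-methoxyphenoxy)acetic acid | COc1cc(Br)ccc1OCC(=O)O | intermediate
3 | (S)-4-benzyloxazolidin-2-one | O=C1OC[C@H](Cc2ccccc2)N1 | starting material
4 | (S)-4-benzyl-3-[2-(4-bromo-2-methoxyphenoxy)acetyl]oxazolidin-2-one | COc1cc(Br)ccc1OCC(=O)N1[C@@H](Cc2ccccc2)COC1=O | intermediate
5 | vanillin | COc1cc(C=O)ccc1O | starting material
6 | 3-methoxy-4-[(triisopropylsilyl)oxy]benzaldehyde | COc1cc(C=O)ccc1O[Si](C(C)C)(C(C)C)C(C)C | intermediate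
7 | dibutylboron (Z)-enolate of 4 | CCCCB(CCCC)O/C(N1[C@@H](Cc2ccccc2)COC1=O)=C\Oc1ccc(Br)cc1OC | intermediate (not isolated)
8 | (S)-4-benzyl-3-[(2S,3R)-2-(4-bromo-2-methoxyphenoxy)-3-hydroxy-3-(ArB)propanoyl]oxazolidin-2-one | COc1cc(Br)ccc1O[C@H](C(=O)N1[C@@H](Cc2ccccc2)COC1=O)[C@H](O)c1ccc(O[Si](C(C)C)(C(C)C)C(C)C)c(OC)c1 | intermediate
9 | (1R,2R)-2-(4-bromo-2-methoxyphenoxy)-1-(ArB)propane-1,3-diol | COc1cc(Br)ccc1O[C@H](CO)[C@H](O)c1ccc(O[Si](C(C)C)(C(C)C)C(C)C)c(OC)c1 | intermediate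
10 | ArA–Br, the 1,3-bis-TBS ether of 9 | COc1cc(Br)ccc1O[C@H](CO[Si](C)(C)C(C)(C)C)[C@H](O[Si](C)(C)C(C)(C)C)c1ccc(O[Si](C(C)C)(C(C)C)C(C)C)c(OC)c1 | intermediate
11 | ArA–Li, aryllithium from 10 | COc1cc([Li])ccc1O[C@H](CO[Si](C)(C)C(C)(C)C)[C@H](O[Si](C)(C)C(C)(C)C)c1ccc(O[Si](C(C)C)(C(C)C)C(C)C)c(OC)c1 | intermediate (not isolated)
12 | ArA–CHO, 3-methoxy-4-{[(1R,2R)-1,3-bis(TBSO)-1-(ArB)propan-2-yl]oxy}benzaldehyde | COc1cc(C=O)ccc1O[C@H](CO[Si](C)(C)C(C)(C)C)[C@H](O[Si](C)(C)C(C)(C)C)c1ccc(O[Si](C(C)C)(C(C)C)C(C)C)c(OC)c1 | intermediate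
13 | methyl 3-(4-hydroxy-3-methoxyphenyl)propanoate | COC(=O)CCc1ccc(O)c(OC)c1 | starting material
14 | methyl 3-(ArB)propanoate | COC(=O)CCc1ccc(O[Si](C(C)C)(C(C)C)C(C)C)c(OC)c1 | intermediate
15 | 3-(ArB)propanal | O=CCCc1ccc(O[Si](C(C)C)(C(C)C)C(C)C)c(OC)c1 | intermediate
16 | (E)-3-(ArA)-2-[(ArB)methyl]prop-2-enal | O=C/C(Cc1ccc(O[Si](C(C)C)(C(C)C)C(C)C)c(OC)c1)=C/c1ccc(O[C@H](CO[Si](C)(C)C(C)(C)C)[C@H](O[Si](C)(C)C(C)(C)C)c2ccc(O[Si](C(C)C)(C(C)C)C(C)C)c(OC)c2)c(OC)c1 | intermediate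
17 | (E)-3-(ArA)-2-[(ArB)methyl]prop-2-en-1-ol | OC/C(Cc1ccc(O[Si](C(C)C)(C(C)C)C(C)C)c(OC)c1)=C/c1ccc(O[C@H](CO[Si](C)(C)C(C)(C)C)[C@H](O[Si](C)(C)C(C)(C)C)c2ccc(O[Si](C(C)C)(C(C)C)C(C)C)c(OC)c2)c(OC)c1 | intermediate
18 | (E)-3-(ArA)-2-[(ArB)methyl]prop-2-en-1-yl 2-bromoacetate | BrCC(=O)OC/C(Cc1ccc(O[Si](C(C)C)(C(C)C)C(C)C)c(OC)c1)=C/c1ccc(O[C@H](CO[Si](C)(C)C(C)(C)C)[C@H](O[Si](C)(C)C(C)(C)C)c2ccc(O[Si](C(C)C)(C(C)C)C(C)C)c(OC)c2)c(OC)c1 | intermediate
19 | (E)-3-(ArA)-2-[(ArB)methyl]prop-2-en-1-yl 2-diazoacetate | [N-]=[N+]=CC(=O)OC/C(Cc1ccc(O[Si](C(C)C)(C(C)C)C(C)C)c(OC)c1)=C/c1ccc(O[C@H](CO[Si](C)(C)C(C)(C)C)[C@H](O[Si](C)(C)C(C)(C)C)c2ccc(O[Si](C(C)C)(C(C)C)C(C)C)c(OC)c2)c(OC)c1 | intermediate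
20 | (1R,5S,6S)-6-(ArA)-5-[(ArB)methyl]-3-oxabicyclo[3.1.0]hexan-2-one | O=C1OC[C@@]2(Cc3ccc(O[Si](C(C)C)(C(C)C)C(C)C)c(OC)c3)[C@H](c3ccc(O[C@H](CO[Si](C)(C)C(C)(C)C)[C@H](O[Si](C)(C)C(C)(C)C)c4ccc(O[Si](C(C)C)(C(C)C)C(C)C)c(OC)c4)c(OC)c3)[C@@H]12 | intermediate
21 | [(1S,2R,3S)-3-(ArA)-1-[(ArB)methyl]cyclopropane-1,2-diyl]dimethanol | OC[C@@]1(Cc2ccc(O[Si](C(C)C)(C(C)C)C(C)C)c(OC)c2)[C@H](c2ccc(O[C@H](CO[Si](C)(C)C(C)(C)C)[C@H](O[Si](C)(C)C(C)(C)C)c3ccc(O[Si](C(C)C)(C(C)C)C(C)C)c(OC)c3)c(OC)c2)[C@H]1CO | intermediate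
22 | [(1S,2R,3S)-3-(ArA)-1-[(ArB)methyl]-2-(TBSO-methyl)cyclopropyl]methanol | OC[C@@]1(Cc2ccc(O[Si](C(C)C)(C(C)C)C(C)C)c(OC)c2)[C@H](c2ccc(O[C@H](CO[Si](C)(C)C(C)(C)C)[C@H](O[Si](C)(C)C(C)(C)C)c3ccc(O[Si](C(C)C)(C(C)C)C(C)C)c(OC)c3)c(OC)c2)[C@H]1CO[Si](C)(C)C(C)(C)C | intermediate
23 | (1S,2R,3S)-3-(ArA)-1-[(ArB)methyl]-2-(TBSO-methyl)cyclopropane-1-carbaldehyde | O=C[C@@]1(Cc2ccc(O[Si](C(C)C)(C(C)C)C(C)C)c(OC)c2)[C@H](c2ccc(O[C@H](CO[Si](C)(C)C(C)(C)C)[C@H](O[Si](C)(C)C(C)(C)C)c3ccc(O[Si](C(C)C)(C(C)C)C(C)C)c(OC)c3)c(OC)c2)[C@H]1CO[Si](C)(C)C(C)(C)C | intermediate (not isolated)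
24 | (2S,3R)-2-(ArA)-4-[(ArB)methyl]-3-(TBSO-methyl)-2,3-dihydrofuran | COc1cc(CC2=CO[C@H](c3ccc(O[C@H](CO[Si](C)(C)C(C)(C)C)[C@H](O[Si](C)(C)C(C)(C)C)c4ccc(O[Si](C(C)C)(C(C)C)C(C)C)c(OC)c4)c(OC)c3)[C@H]2CO[Si](C)(C)C(C)(C)C)ccc1O[Si](C(C)C)(C(C)C)C(C)C | intermediate
25 | tertiary alkylborane from 24 (BH2 on the oxolane carbon and face that later carry OH) | COc1cc(C[C@@]2([BH2])CO[C@H](c3ccc(O[C@H](CO[Si](C)(C)C(C)(C)C)[C@H](O[Si](C)(C)C(C)(C)C)c4ccc(O[Si](C(C)C)(C(C)C)C(C)C)c(OC)c4)c(OC)c3)[C@H]2CO[Si](C)(C)C(C)(C)C)ccc1O[Si](C(C)C)(C(C)C)C(C)C | intermediate (not isolated)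
26 | (3S,4R,5S)-5-(ArA)-3-[(ArB)methyl]-4-(TBSO-methyl)oxolan-3-ol | COc1cc(C[C@@]2(O)CO[C@H](c3ccc(O[C@H](CO[Si](C)(C)C(C)(C)C)[C@H](O[Si](C)(C)C(C)(C)C)c4ccc(O[Si](C(C)C)(C(C)C)C(C)C)c(OC)c4)c(OC)c3)[C@H]2CO[Si](C)(C)C(C)(C)C)ccc1O[Si](C(C)C)(C(C)C)C(C)C | intermediate
27 | (3S,4R,5S)-5-{4-[(1R,2R)-1,3-dihydroxy-1-(4-hydroxy-3-methoxyphenyl)propan-2-yl]oxy-3-methoxyphenyl}-3-[(4-hydroxy-3-methoxyphenyl)methyl]-4-(hydroxymethyl)oxolan-3-ol | COc1cc(C[C@@]2(O)CO[C@H](c3ccc(O[C@H](CO)[C@H](O)c4ccc(O)c(OC)c4)c(OC)c3)[C@H]2CO)ccc1O | target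

## Summary and risks

Total step count: 19. Longest linear sequence: 16 steps (steps 1, 2, 4, 5, 6, 7, 10, 11, 12, 13, 14, 15, 16, 17, 18, 19).

**Step 14.** The risk is weak discrimination between the two alkene faces in carbene transfer, because the catalyst class is documented for less substituted allyl esters than this 2,3-disubstituted one; 20 would then carry its epimer at all three cyclopropane carbons, and only the CH–CH2O centre is kept to the end. Fallback: stereochemical purity is secured by separation of a covalent chiral derivative instead of by catalyst control. It sets out from 22 (made as in steps 15 and 16 from material of insufficient purity). The free neopentyl-type hydroxyl of 22 is esterified with (S)-2-methoxy-2-phenylacetic acid (DCC, DMAP) to give the mandelate-type ester F1, whose chiral acyl group sits next to the cyclopropane. F1 should be separable from its cyclopropane epimer by chromatography or crystallisation. Cleavage with DIBAL-H at −78 °C comes back to the route at 22.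

**Step 17.** The risk is over-reaction of the acid-labile enol ether under the Lewis acid: re-ionisation of the benzylic C–O bond followed by Friedel–Crafts capture by ring B, loss of trans control, or oligomerisation. Fallback: the ring expansion is moved to the carboxylic acid level and the enol ether is released under base. It sets out from 22. Oxidation with TEMPO (cat.) and PhI(OAc)2 in MeCN/pH 7 buffer gives the cyclopropanecarboxylic acid F2. With a trace of TsOH this donor–acceptor acid should ring-expand, by carboxyl capture of the benzylic carbon, to the robust trans,trans γ-butyrolactone F3. DIBAL-H at −78 °C gives the lactol F4, and MsCl/Et3N eliminates it to the enol ether, coming back to the route at 24.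

**Step 18.** The risk is addition of borane with the wrong regiochemistry or to the wrong face of the trisubstituted enol ether, or β-alkoxy elimination (ring opening) of the β-boryl ether before oxidation. Fallback: oxygen is delivered first and hydride second. It sets out from 24. Dimethyldioxirane in acetone/CH2Cl2 at −40 °C epoxidises the enol ether anti to the CH2OTBS group to give the epoxide F5 (an epoxy acetal of the 1,2-anhydro-sugar type). DIBAL-H (or LiBHEt3) at −78 °C delivers hydride to the acetal carbon with the tertiary C–O bond retained, coming back to the route at 26.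

## Further compounds

F1 | step 14 | [(1S,2R,3S)-3-(ArA)-1-[(ArB)methyl]-2-(TBSO-methyl)cyclopropyl]methyl (2S)-2-methoxy-2-phenylacetate | CO[C@H](C(=O)OC[C@@]1(Cc2ccc(O[Si](C(C)C)(C(C)C)C(C)C)c(OC)c2)[C@H](c2ccc(O[C@H](CO[Si](C)(C)C(C)(C)C)[C@H](O[Si](C)(C)C(C)(C)C)c3ccc(O[Si](C(C)C)(C(C)C)C(C)C)c(OC)c3)c(OC)c2)[C@H]1CO[Si](C)(C)C(C)(C)C)c1ccccc1
F2 | step 17 | (1S,2R,3S)-3-(ArA)-1-[(ArB)methyl]-2-(TBSO-methyl)cyclopropane-1-carboxylic acid | OC(=O)[C@@]1(Cc2ccc(O[Si](C(C)C)(C(C)C)C(C)C)c(OC)c2)[C@H](c2ccc(O[C@H](CO[Si](C)(C)C(C)(C)C)[C@H](O[Si](C)(C)C(C)(C)C)c3ccc(O[Si](C(C)C)(C(C)C)C(C)C)c(OC)c3)c(OC)c2)[C@H]1CO[Si](C)(C)C(C)(C)C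
F3 | step 17 | (3S,4R,5S)-5-(ArA)-3-[(ArB)methyl]-4-(TBSO-methyl)oxolan-2-one | COc1cc(C[C@@H]2C(=O)O[C@H](c3ccc(O[C@H](CO[Si](C)(C)C(C)(C)C)[C@H](O[Si](C)(C)C(C)(C)C)c4ccc(O[Si](C(C)C)(C(C)C)C(C)C)c(OC)c4)c(OC)c3)[C@H]2CO[Si](C)(C)C(C)(C)C)ccc1O[Si](C(C)C)(C(C)C)C(C)C
F4 | step 17 | (3S,4R,5S)-5-(ArA)-3-[(ArB)methyl]-4-(TBSO-methyl)oxolan-2-ol (both anomers) | COc1cc(C[C@@H]2C(O)O[C@H](c3ccc(O[C@H](CO[Si](C)(C)C(C)(C)C)[C@H](O[Si](C)(C)C(C)(C)C)c4ccc(O[Si](C(C)C)(C(C)C)C(C)C)c(OC)c4)c(OC)c3)[C@H]2CO[Si](C)(C)C(C)(C)C)ccc1O[Si](C(C)C)(C(C)C)C(C)C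
F5 | step 18 | tert-butyl{[(1S,3S,4R,5S)-3-(ArA)-5-[(ArB)methyl]-2,6-dioxabicyclo[3.1.0]hexan-4-yl]methoxy}dimethylsilane | COc1cc(C[C@@]23O[C@@H]2O[C@H](c4ccc(O[C@H](CO[Si](C)(C)C(C)(C)C)[C@H](O[Si](C)(C)C(C)(C)C)c5ccc(O[Si](C(C)C)(C(C)C)C(C)C)c(OC)c5)c(OC)c4)[C@H]3CO[Si](C)(C)C(C)(C)C)ccc1O[Si](C(C)C)(C(C)C)C(C)C
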